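**Retrosynthetic overview**

- The last bond made is the depside ester C(=O)–OAr: it is cut into 2-(benzyloxy)-4-methoxy-6-propylbenzoic acid and commercial methyl 2,4-dihydroxy-3,6-dimethylbenzoate (B ring bought intact, acylated at its free 4-OH). A final hydrogenolysis frees the A-ring 2-OH.
- The acid comes from methyl 2,4-dihydroxy-6-propylbenzoate by 4-O-methylation, 2-O-benzylation and saponification.
- That arene comes from a cyclohexane-1,3-dione ester by dehydrogenative aromatisation. Its ring is cut at C1–C6 (intermolecular Michael addition of dimethyl malonate to (E)-hept-3-en-2-one, the key C–C bond) and at C2–C3 (intramolecular Claisen closure).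
- Ring order: only the A-ring carbocycle is built (Michael, Claisen ring closure, aromatisation); the B ring is a purchased arene and is attached last through the ester.

Assumption: the target SMILES has no stereocentre and no stereogenic double bond, so the compound is achiral and no asymmetric step is needed.

**Route**

Step 1
Reactants: 1 dimethyl malonate; 2 (E)-hept-3-en-2-one
Product: 4 methyl 2-hydroxy-4-oxo-6-propylcyclohex-2-ene-1-carboxylate (racemic), via Michael adduct 3 (not isolated)
Conditions: NaOMe (1.1 equiv), MeOH, reflux, 4 h; then cold aq. HCl to pH 3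
Reagents that add atoms: none
Why: Michael addition of sodiomalonate to the enone β-carbon makes the key C–C bond (future C1–C6 of the A ring), and the methyl ketone enolate then closes the ring by intramolecular Claisen (Dieckmann-type) condensation, driven by formation of the stabilised β-diketone enolate; the two new stereocentres are racemic and are erased in step 2.

Step 2
Reactants: 4 methyl 2-hydroxy-4-oxo-6-propylcyclohex-2-ene-1-carboxylate
Product: 6 methyl 2,4-dihydroxy-6-propylbenzoate, via bromodione 5 (not isolated)
Conditions: Br2 (1.05 equiv), DMF, 0 °C to rt, 1 h; then 80 °C, 14 h; aq. NaHSO3 work-up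
Reagents that add atoms: none
Why: α-bromination of the enolised β-diketone followed by thermal loss of HBr (after HBr-mediated bromine transposition) gives a cyclohexadienone that tautomerises irreversibly to the resorcinol, a halogenation/dehydrohalogenation aromatisation that keeps the methyl ester at 80 °C.

Step 3
Reactants: 6 methyl 2,4-dihydroxy-6-propylbenzoate
Product: 7 methyl 2-hydroxy-4-methoxy-6-propylbenzoate
Conditions: MeI (1.05 equiv), K2CO3 (1.2 equiv), acetone, reflux, 8 h
Reagents that add atoms: iodomethane (MeI), CI
Why: Williamson O-methylation goes selectively at the 4-OH because the 2-OH is hydrogen-bonded to the ester carbonyl and is both less acidic and less nucleophilic.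

Step 4
Reactants: 7 methyl 2-hydroxy-4-methoxy-6-propylbenzoate
Product: 8 methyl 2-(benzyloxy)-4-methoxy-6-propylbenzoate
Conditions: BnBr (1.3 equiv), K2CO3 (2 equiv), DMF, 70 °C, 12 h
Reagents that add atoms: benzyl bromide (BnBr), BrCc1ccccc1
Why: under forcing Williamson conditions (polar aprotic solvent, heat) the remaining chelated phenol is benzylated, masking it for the later acylation.

Step 5
Reactants: 8 methyl 2-(benzyloxy)-4-methoxy-6-propylbenzoate
Product: 9 2-(benzyloxy)-4-methoxy-6-propylbenzoic acid
Conditions: KOH (10 equiv), DMSO–H2O (4:1), 90 °C, 8 h; then cold 2 M HCl to pH 2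
Reagents that add atoms: potassium hydroxide, [K+].[OH-] (supplies the carboxyl OH oxygen)
Why: poorly solvated hydroxide in aqueous DMSO saponifies the di-ortho-substituted benzoate, and both aryl ethers are inert to base; cold acidification avoids decarboxylation.

Step 6
Reactants: 9 2-(benzyloxy)-4-methoxy-6-propylbenzoic acid; 10 methyl 2,4-dihydroxy-3,6-dimethylbenzoate
Product: 12 methyl 4-{[2-(benzyloxy)-4-methoxy-6-propylbenzoyl]oxy}-2-hydroxy-3,6-dimethylbenzoate, via mixed anhydride 11 (not isolated)
Conditions: TFAA (4 equiv), dry toluene, rt, 4 h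
Reagents that add atoms: none
Why: TFAA turns the hindered electron-rich acid into an acylium-like mixed trifluoroacetic anhydride that O-acylates the only non-chelated phenol of 10 (the 4-OH; the 2-OH is hydrogen-bonded and flanked by CO2Me and CH3), a mixed-anhydride esterification standard for depsides.

Step 7
Reactants: 12 methyl 4-{[2-(benzyloxy)-4-methoxy-6-propylbenzoyl]oxy}-2-hydroxy-3,6-dimethylbenzoate
Product: 13 Peruvinide A, methyl 2-hydroxy-4-[(2-hydroxy-4-methoxy-6-propylbenzoyl)oxy]-3,6-dimethylbenzoate
Conditions: H2 (1 atm), 10% Pd/C, EtOAc, rt, 3 h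
Reagents that add atoms: none
Why: catalytic hydrogenolysis cleaves the benzyl ether under neutral conditions and leaves the aryl ester, methyl ester and aryl methyl ether untouched.

**Compound list**

1 | dimethyl malonate | COC(=O)CC(=O)OC | starting material
2 | (E)-hept-3-en-2-one | CCC/C=C/C(C)=O | starting material
3 | dimethyl 2-(2-oxoheptan-4-yl)propanedioate (Michael adduct, racemic) | CCCC(CC(C)=O)C(C(=O)OC)C(=O)OC | intermediate
4 | methyl 2-hydroxy-4-oxo-6-propylcyclohex-2-ene-1-carboxylate (racemic, enol form of the 2,4-dione; stereocentres removed in step 2) | CCCC1CC(=O)C=C(O)C1C(=O)OC | intermediate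
5 | methyl 3-bromo-2-hydroxy-4-oxo-6-propylcyclohex-2-ene-1-carboxylate (bromodione, racemic) | CCCC1CC(=O)C(Br)=C(O)C1C(=O)OC | intermediate
6 | methyl 2,4-dihydroxy-6-propylbenzoate | CCCc1cc(O)cc(O)c1C(=O)OC | intermediate
7 | methyl 2-hydroxy-4-methoxy-6-propylbenzoate | CCCc1cc(OC)cc(O)c1C(=O)OC | intermediate
8 | methyl 2-(benzyloxy)-4-methoxy-6-propylbenzoate | CCCc1cc(OC)cc(OCc2ccccc2)c1C(=O)OC | intermediate
9 | 2-(benzyloxy)-4-methoxy-6-propylbenzoic acid | CCCc1cc(OC)cc(OCc2ccccc2)c1C(=O)O | intermediate
10 | methyl 2,4-dihydroxy-3,6-dimethylbenzoate (methyl β-orcinolcarboxylate, commercial fragrance chemical) | COC(=O)c1c(C)cc(O)c(C)c1O | starting material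
11 | 2-(benzyloxy)-4-methoxy-6-propylbenzoic trifluoroacetic anhydride (mixed anhydride) | CCCc1cc(OC)cc(OCc2ccccc2)c1C(=O)OC(=O)C(F)(F)F | intermediate
12 | methyl 4-{[2-(benzyloxy)-4-methoxy-6-propylbenzoyl]oxy}-2-hydroxy-3,6-dimethylbenzoate | CCCc1cc(OC)cc(OCc2ccccc2)c1C(=O)Oc1cc(C)c(C(=O)OC)c(O)c1C | intermediate
13 | Peruvinide A, methyl 2-hydroxy-4-[(2-hydroxy-4-methoxy-6-propylbenzoyl)oxy]-3,6-dimethylbenzoate (achiral) | CCCc1cc(OC)cc(O)c1C(=O)Oc1cc(C)c(C(=O)OC)c(O)c1C | target

**Step count and risks**

Total step count: 7. Longest linear sequence: 7 steps (from 1 and 2 to 13); compound 10 is purchased and enters at step 6.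

The three steps most likely to fail:

Step 2 (aromatisation; risk of ring over-bromination or incomplete loss of HBr). The fallback sets out from 4. Exhaustive treatment with Br2 (3.1 equiv) in AcOH at rt deliberately dehydrogenates and ring-brominates in one operation to give crystalline methyl 3,5-dibromo-2,4-dihydroxy-6-propylbenzoate F1. Both C–Br bonds are then removed by hydrogenolysis (H2, 10% Pd/C, NaOAc, MeOH, rt), which comes back to the route at 6.

Step 5 (saponification of the di-ortho-substituted ester; risk of very slow or incomplete hydrolysis). The fallback sets out from 8 and avoids attack of hydroxide on the shielded carbonyl by a redox detour. LiAlH4 in THF (0 °C to rt) reduces the ester to [2-(benzyloxy)-4-methoxy-6-propylphenyl]methanol F2. MnO2 in CH2Cl2 oxidises this benzylic alcohol to 2-(benzyloxy)-4-methoxy-6-propylbenzaldehyde F3. Pinnick oxidation (NaClO2, NaH2PO4, 2-methyl-2-butene, t-BuOH–H2O, rt) then gives the acid, coming back to the route at 9.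

Step 6 (esterification of a hindered acid; risk of low conversion, trifluoroacetylation or C-acylation of the phenol). The fallback sets out from 9 and reverses the order of deprotection and coupling. Hydrogenolysis (H2, Pd/C, EtOAc) gives 2-hydroxy-4-methoxy-6-propylbenzoic acid (divaricatinic acid) F4, which is less hindered and whose 2-OH is hydrogen-bonded and unreactive. F4 is condensed directly with 10 by carbodiimide activation (DCC, dry toluene, rt), acylating the 4-OH of 10. This comes back to the route at 13, so step 7 is no longer needed.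

**Further compounds**

F1 | step 2 | methyl 3,5-dibromo-2,4-dihydroxy-6-propylbenzoate | CCCc1c(Br)c(O)c(Br)c(O)c1C(=O)OC
F2 | step 5 | [2-(benzyloxy)-4-methoxy-6-propylphenyl]methanol | CCCc1cc(OC)cc(OCc2ccccc2)c1CO
F3 | step 5 | 2-(benzyloxy)-4-methoxy-6-propylbenzaldehyde | CCCc1cc(OC)cc(OCc2ccccc2)c1C=O
F4 | step 6 | 2-hydroxy-4-methoxy-6-propylbenzoic acid (divaricatinic acid) | CCCc1cc(OC)cc(O)c1C(=O)O
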